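**Retrosynthetic overview**

- The strategy rests on ring D, the 2,4,6-trioxygenated benzoyl ring: its C1 carries the ketone carbon and the neighbouring C2 carries an oxygen. This ortho acyl-carbon/oxygen pair is cut back to a carboxylic acid and 3,5-bis(benzyloxy)benzyne, so the ketone C–C1(aryl) bond and the C2–O bond are made together.
- The acid 18 comes from an Evans alkylation that makes the Cα–Cβ bond: the enolate of a (chromon-3-yl)acetyl imide is alkylated with bis[4-(benzyloxy)phenyl]methyl chloride, and (R)-4-benzyloxazolidinone sets Cα as R.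
- The chromonylacetic acid comes from Negishi coupling of a 3-iodochromone with a Reformatsky reagent. Ring C (the pyranone) is the only ring built, in step 5, on ring A from trihydroxyacetophenone; rings B, B' and D arrive intact, and the key step closes no ring.
- The aryne precursor comes from 3,5-bis(benzyloxy)phenol by carbamate-directed ortho-silylation and triflation. All six phenols travel as benzyl ethers and are freed in one final hydrogenolysis.

Key step: step 14

Remark: Cα of the target (bearing H, the ketone carbon, chromone C3 and the diarylmethyl carbon) is R as read from the SMILES; compounds 2, 9 and 19 are assumed to be purchasable reagents.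

**Route**

Step 1
Reactants: 1 4-(benzyloxy)benzaldehyde; 2 [4-(benzyloxy)phenyl]magnesium bromide (THF solution)
Product: 3 bis[4-(benzyloxy)phenyl]methanol
Conditions: THF, 0 °C → rt; H2O quench
Reagents that add atoms: none
Why: Grignard addition to an aryl aldehyde should give the symmetrical benzhydrol, and no stereocenter arises because the two aryl groups are identical.

Step 2
Reactants: 3 bis[4-(benzyloxy)phenyl]methanol
Product: 4 bis[4-(benzyloxy)phenyl]methyl chloride
Conditions: SOCl2, CH2Cl2, 0 °C → rt; evaporate, use crude at once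
Reagents that add atoms: thionyl chloride, ClS(Cl)=O
Why: Chlorodehydroxylation through the chlorosulfite and a benzhydryl cation stabilised by two para-alkoxy groups should be fast, and the by-products are gases, so the moisture-sensitive chloride needs no purification.

Step 3
Reactants: 5 2',4',6'-trihydroxyacetophenone
Product: 6 1-[2,4-bis(benzyloxy)-6-hydroxyphenyl]ethan-1-one
Conditions: BnBr (2.1 equiv), K2CO3, acetone, reflux
Reagents that add atoms: benzyl bromide, BrCc1ccccc1
Why: Williamson etherification should take the 4-OH and one ortho OH, while the second ortho OH is held in a hydrogen bond to the ketone and stays free.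

Step 4
Reactants: 6 1-[2,4-bis(benzyloxy)-6-hydroxyphenyl]ethan-1-one
Product: 7 (2E)-1-[2,4-bis(benzyloxy)-6-hydroxyphenyl]-3-(dimethylamino)prop-2-en-1-one
Conditions: DMF-DMA, toluene, 95 °C
Reagents that add atoms: N,N-dimethylformamide dimethyl acetal, COC(OC)N(C)C
Why: Condensation of the methyl ketone with the formamide acetal (enaminone formation) installs the carbon that becomes chromone C2.

Step 5
Reactants: 7 (2E)-1-[2,4-bis(benzyloxy)-6-hydroxyphenyl]-3-(dimethylamino)prop-2-en-1-one
Product: 8 5,7-bis(benzyloxy)-3-iodo-4H-chromen-4-one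
Conditions: I2, CHCl3, rt
Reagents that add atoms: iodine, II
Why: Iodocyclisation of an ortho-hydroxyaryl enaminone: iodination at the enaminone α-carbon, 6-exo-trig attack of the phenol oxygen on the iminium carbon and loss of dimethylamine should close ring C with iodine at C3.

Step 6
Reactants: 8 5,7-bis(benzyloxy)-3-iodo-4H-chromen-4-one; 9 (2-tert-butoxy-2-oxoethyl)zinc bromide
Product: 10 tert-butyl [5,7-bis(benzyloxy)-4-oxo-4H-chromen-3-yl]acetate
Conditions: Pd2(dba)3 (2 mol %), XPhos (8 mol %), THF, rt → 50 °C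
Reagents that add atoms: none
Why: Negishi-type coupling of a Reformatsky reagent with the electron-poor vinyl iodide should form the C3–CH2 bond, the mild zinc enolate leaving the chromone carbonyl and C2 alone.

Step 7
Reactants: 10 tert-butyl [5,7-bis(benzyloxy)-4-oxo-4H-chromen-3-yl]acetate
Product: 11 [5,7-bis(benzyloxy)-4-oxo-4H-chromen-3-yl]acetic acid
Conditions: TFA/CH2Cl2 (1:3), 0 °C → rt
Reagents that add atoms: none
Why: Acidolysis of the tert-butyl ester (loss of 2-methylpropene) frees the acid without hydroxide, which would open the pyranone ring, and aryl benzyl ethers should tolerate TFA at room temperature.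

Step 8
Reactants: 11 [5,7-bis(benzyloxy)-4-oxo-4H-chromen-3-yl]acetic acid; 12 (R)-4-benzyl-1,3-oxazolidin-2-one
Product: 14 (4R)-4-benzyl-3-{[5,7-bis(benzyloxy)-4-oxo-4H-chromen-3-yl]acetyl}-1,3-oxazolidin-2-one, via mixed pivalic anhydride 13 (not isolated)
Conditions: t-BuCOCl, Et3N, THF, −20 °C; then LiCl, 12, −20 °C → rt
Reagents that add atoms: none
Why: N-acylation of the oxazolidinone through the mixed pivalic anhydride with LiCl/Et3N activation needs no strong base, so the chromone should be untouched.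

Step 9
Reactants: 14 (4R)-4-benzyl-3-{[5,7-bis(benzyloxy)-4-oxo-4H-chromen-3-yl]acetyl}-1,3-oxazolidin-2-one; 4 bis[4-(benzyloxy)phenyl]methyl chloride
Product: 16 (4R)-4-benzyl-3-{(2R)-2-[5,7-bis(benzyloxy)-4-oxo-4H-chromen-3-yl]-3,3-bis[4-(benzyloxy)phenyl]propanoyl}-1,3-oxazolidin-2-one, via sodium (Z)-enolate 15 (not isolated)
Conditions: NaN(SiMe3)2 (1.05 equiv), THF, −78 °C; then 4 (1.3 equiv), −78 → −20 °C; aq NH4Cl
Reagents that add atoms: none
Why: Evans asymmetric alkylation: the sodium-chelated (Z)-enolate should be attacked by the highly reactive benzhydryl chloride on the face away from the C4 benzyl group of the (R)-auxiliary, which sets Cα as R (the same facial sense that gives (S)-2-arylpropanoates from the (S)-auxiliary and methyl iodide).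

Step 10
Reactants: 16 (4R)-4-benzyl-3-{(2R)-2-[5,7-bis(benzyloxy)-4-oxo-4H-chromen-3-yl]-3,3-bis[4-(benzyloxy)phenyl]propanoyl}-1,3-oxazolidin-2-one
Product: 18 (2R)-2-[5,7-bis(benzyloxy)-4-oxo-4H-chromen-3-yl]-3,3-bis[4-(benzyloxy)phenyl]propanoic acid, via lithium peroxycarboxylate 17 (not isolated)
Conditions: LiOH, H2O2, THF/H2O (3:1), 0 °C; aq Na2SO3; then 1 M HCl to pH 3
Reagents that add atoms: hydrogen peroxide (as lithium hydroperoxide), OO
Why: Hydroperoxide cleavage of the imide attacks the exocyclic carbonyl even when it is hindered, and the weakly basic nucleophile at 0 °C should leave Cα–H and the electron-rich chromone alone.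

Step 11
Reactants: 19 3,5-bis(benzyloxy)phenol
Product: 20 3,5-bis(benzyloxy)phenyl N-(propan-2-yl)carbamate
Conditions: i-PrNCO, Et3N (cat.), CH2Cl2, rt
Reagents that add atoms: isopropyl isocyanate, CC(C)N=C=O
Why: Addition of the phenol to the isocyanate (carbamoylation) installs a directing group that can later be removed under mild base.

Step 12
Reactants: 20 3,5-bis(benzyloxy)phenyl N-(propan-2-yl)carbamate
Product: 24 3,5-bis(benzyloxy)-2-(trimethylsilyl)phenyl N-(propan-2-yl)carbamate, via N-silyl carbamate 21 (not isolated), via ortho-lithiated N-silyl carbamate 22 (not isolated), via N-silyl C-silyl carbamate 23 (not isolated)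
Conditions: TBSOTf, TMEDA, Et2O, 0 °C → rt; n-BuLi, TMEDA, −78 °C; Me3SiCl, −78 °C → rt; aq NaHSO4
Reagents that add atoms: chlorotrimethylsilane, C[Si](C)(C)Cl
Why: Directed ortho-metalation: the N-silylated carbamate should steer lithiation to C2, the position flanked by the carbamate oxygen and a benzyloxy group, and silyl chloride quench followed by acidic work-up removes the N-silyl group.

Step 13
Reactants: 24 3,5-bis(benzyloxy)-2-(trimethylsilyl)phenyl N-(propan-2-yl)carbamate
Product: 26 3,5-bis(benzyloxy)-2-(trimethylsilyl)phenyl trifluoromethanesulfonate, via 3,5-bis(benzyloxy)-2-(trimethylsilyl)phenol 25 (not isolated)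
Conditions: DBU, Et2NH, MeCN, 40 °C; then PhNTf2, rt
Reagents that add atoms: N-phenylbis(trifluoromethanesulfonimide), O=S(=O)(N(c1ccccc1)S(=O)(=O)C(F)(F)F)C(F)(F)F
Why: E1cB cleavage of the secondary carbamate (the isocyanate is trapped by diethylamine) gives the phenoxide, which is triflated in the same flask, so the silyl phenol is never exposed to protodesilylation.

Step 14
Reactants: 18 (2R)-2-[5,7-bis(benzyloxy)-4-oxo-4H-chromen-3-yl]-3,3-bis[4-(benzyloxy)phenyl]propanoic acid; 26 3,5-bis(benzyloxy)-2-(trimethylsilyl)phenyl trifluoromethanesulfonate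
Product: 29 (2R)-1-[2,4-bis(benzyloxy)-6-hydroxyphenyl]-2-[5,7-bis(benzyloxy)-4-oxo-4H-chromen-3-yl]-3,3-bis[4-(benzyloxy)phenyl]propan-1-one, via cesium carboxylate 27 (not isolated), via 3,5-bis(benzyloxy)benzyne 28 (not isolated)
Conditions: Cs2CO3 (0.5 equiv), MeOH, evaporate and dry; then 26 (1.3 equiv, slow addition), CsF (3 equiv), 18-crown-6, THF, 65 °C; 1 M HCl work-up
Reagents that add atoms: none
Why: Fluoride attack on silicon of 26 with loss of triflate releases benzyne 28, and the carboxylate oxygen of 27 adds at C1, the aryne carbon remote from the C3 benzyloxy group, so that the aryl anion forms at C2 where the adjacent C–O bond stabilises it inductively (the usual regiochemistry of 3-alkoxyarynes). The C2 anion then adds to the ester carbonyl through a four-membered transition structure and the acyl C–O bond breaks, which delivers the acyl group to C2 and leaves the oxygen on C1 as phenoxide; this is the acyl C–O σ-insertion of an aryne into a carboxylic acid, the known way to ortho-hydroxyaryl ketones, run here on a dried cesium salt instead of the free acid. No ring is closed (the benzoxete alkoxide is only a transient) and no new stereocenter is made. The acyl group migrates with Cα attached and untouched, so the R configuration from step 9 should be kept provided acyl transfer is faster than proton transfer from Cα–H to the aryl anion, which the absence of HF or any other proton source and the crowding around Cα–H are meant to secure. Site selectivity (ketone carbon between the C–OH and a C–OBn carbon) rests on the C3 benzyloxy group of 28, and chemoselectivity on the carboxylate being by far the best nucleophile present, the chromone, benzyl ethers and electron-rich arenes being poor aryne partners. Crown-ether-solubilised CsF should let the aryne form at 65 °C, well below the sealed-tube temperatures usual for the free-acid protocol, and the product rests as a twisted 2,6-dioxygenated aryl ketone phenoxide, which disfavours enolisation toward Cα.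

Step 15
Reactants: 29 (2R)-1-[2,4-bis(benzyloxy)-6-hydroxyphenyl]-2-[5,7-bis(benzyloxy)-4-oxo-4H-chromen-3-yl]-3,3-bis[4-(benzyloxy)phenyl]propan-1-one
Product: 30 (2R)-2-(5,7-dihydroxy-4-oxo-4H-chromen-3-yl)-3,3-bis(4-hydroxyphenyl)-1-(2,4,6-trihydroxyphenyl)propan-1-one (CNP0106875.1)
Conditions: H2 (1 atm), 10% Pd/C, EtOAc/MeOH, rt
Reagents that add atoms: none
Why: Catalytic hydrogenolysis should cleave all six aryl benzyl ethers under neutral conditions that do not enolise the ketone, while the chelated, doubly ortho-substituted aryl ketone and the chromone C2=C3 bond are slow to reduce at one atmosphere if the reaction is stopped when hydrogen uptake ends.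

**Compound list**

1 | 4-(benzyloxy)benzaldehyde | O=Cc1ccc(OCc2ccccc2)cc1 | starting material
2 | [4-(benzyloxy)phenyl]magnesium bromide | Br[Mg]c1ccc(OCc2ccccc2)cc1 | starting material
3 | bis[4-(benzyloxy)phenyl]methanol | OC(c1ccc(OCc2ccccc2)cc1)c1ccc(OCc2ccccc2)cc1 | intermediate
4 | bis[4-(benzyloxy)phenyl]methyl chloride | ClC(c1ccc(OCc2ccccc2)cc1)c1ccc(OCc2ccccc2)cc1 | intermediate
5 | 2',4',6'-trihydroxyacetophenone | CC(=O)c1c(O)cc(O)cc1O | starting material
6 | 1-[2,4-bis(benzyloxy)-6-hydroxyphenyl]ethan-1-one | CC(=O)c1c(O)cc(OCc2ccccc2)cc1OCc1ccccc1 | intermediate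
7 | (2E)-1-[2,4-bis(benzyloxy)-6-hydroxyphenyl]-3-(dimethylamino)prop-2-en-1-one | CN(C)/C=C/C(=O)c1c(O)cc(OCc2ccccc2)cc1OCc1ccccc1 | intermediate
8 | 5,7-bis(benzyloxy)-3-iodo-4H-chromen-4-one | Ic1coc2cc(OCc3ccccc3)cc(OCc3ccccc3)c2c1=O | intermediate
9 | (2-tert-butoxy-2-oxoethyl)zinc bromide | CC(C)(C)OC(=O)C[Zn]Br | starting material
10 | tert-butyl [5,7-bis(benzyloxy)-4-oxo-4H-chromen-3-yl]acetate | CC(C)(C)OC(=O)Cc1coc2cc(OCc3ccccc3)cc(OCc3ccccc3)c2c1=O | intermediate
11 | [5,7-bis(benzyloxy)-4-oxo-4H-chromen-3-yl]acetic acid | OC(=O)Cc1coc2cc(OCc3ccccc3)cc(OCc3ccccc3)c2c1=O | intermediate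
12 | (R)-4-benzyl-1,3-oxazolidin-2-one | O=C1N[C@H](Cc2ccccc2)CO1 | starting material
13 | [5,7-bis(benzyloxy)-4-oxo-4H-chromen-3-yl]acetic pivalic anhydride | CC(C)(C)C(=O)OC(=O)Cc1coc2cc(OCc3ccccc3)cc(OCc3ccccc3)c2c1=O | intermediate
14 | (4R)-4-benzyl-3-{[5,7-bis(benzyloxy)-4-oxo-4H-chromen-3-yl]acetyl}-1,3-oxazolidin-2-one | O=C(Cc1coc2cc(OCc3ccccc3)cc(OCc3ccccc3)c2c1=O)N1C(=O)OC[C@H]1Cc1ccccc1 | intermediate
15 | sodium (Z)-enolate of 14 | [Na+].[O-]/C(=C\c1coc2cc(OCc3ccccc3)cc(OCc3ccccc3)c2c1=O)N1C(=O)OC[C@H]1Cc1ccccc1 | intermediate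
16 | (4R)-4-benzyl-3-{(2R)-2-[5,7-bis(benzyloxy)-4-oxo-4H-chromen-3-yl]-3,3-bis[4-(benzyloxy)phenyl]propanoyl}-1,3-oxazolidin-2-one | O=C(N1C(=O)OC[C@H]1Cc1ccccc1)[C@@H](c1coc2cc(OCc3ccccc3)cc(OCc3ccccc3)c2c1=O)C(c1ccc(OCc2ccccc2)cc1)c1ccc(OCc2ccccc2)cc1 | intermediate
17 | lithium (2R)-2-[5,7-bis(benzyloxy)-4-oxo-4H-chromen-3-yl]-3,3-bis[4-(benzyloxy)phenyl]propaneperoxoate | [Li+].[O-]OC(=O)[C@@H](c1coc2cc(OCc3ccccc3)cc(OCc3ccccc3)c2c1=O)C(c1ccc(OCc2ccccc2)cc1)c1ccc(OCc2ccccc2)cc1 | intermediate
18 | (2R)-2-[5,7-bis(benzyloxy)-4-oxo-4H-chromen-3-yl]-3,3-bis[4-(benzyloxy)phenyl]propanoic acid | OC(=O)[C@@H](c1coc2cc(OCc3ccccc3)cc(OCc3ccccc3)c2c1=O)C(c1ccc(OCc2ccccc2)cc1)c1ccc(OCc2ccccc2)cc1 | intermediate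
19 | 3,5-bis(benzyloxy)phenol | Oc1cc(OCc2ccccc2)cc(OCc2ccccc2)c1 | starting material
20 | 3,5-bis(benzyloxy)phenyl N-(propan-2-yl)carbamate | CC(C)NC(=O)Oc1cc(OCc2ccccc2)cc(OCc2ccccc2)c1 | intermediate
21 | 3,5-bis(benzyloxy)phenyl N-(tert-butyldimethylsilyl)-N-(propan-2-yl)carbamate | CC(C)N(C(=O)Oc1cc(OCc2ccccc2)cc(OCc2ccccc2)c1)[Si](C)(C)C(C)(C)C | intermediate
22 | 2-lithio derivative of 21 | [Li]c1c(OC(=O)N(C(C)C)[Si](C)(C)C(C)(C)C)cc(OCc2ccccc2)cc1OCc1ccccc1 | intermediate
23 | 3,5-bis(benzyloxy)-2-(trimethylsilyl)phenyl N-(tert-butyldimethylsilyl)-N-(propan-2-yl)carbamate | C[Si](C)(C)c1c(OC(=O)N(C(C)C)[Si](C)(C)C(C)(C)C)cc(OCc2ccccc2)cc1OCc1ccccc1 | intermediate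
24 | 3,5-bis(benzyloxy)-2-(trimethylsilyl)phenyl N-(propan-2-yl)carbamate | C[Si](C)(C)c1c(OC(=O)NC(C)C)cc(OCc2ccccc2)cc1OCc1ccccc1 | intermediate
25 | 3,5-bis(benzyloxy)-2-(trimethylsilyl)phenol | C[Si](C)(C)c1c(O)cc(OCc2ccccc2)cc1OCc1ccccc1 | intermediate
26 | 3,5-bis(benzyloxy)-2-(trimethylsilyl)phenyl trifluoromethanesulfonate | C[Si](C)(C)c1c(OCc2ccccc2)cc(OCc2ccccc2)cc1OS(=O)(=O)C(F)(F)F | intermediate
27 | cesium (2R)-2-[5,7-bis(benzyloxy)-4-oxo-4H-chromen-3-yl]-3,3-bis[4-(benzyloxy)phenyl]propanoate | [Cs+].[O-]C(=O)[C@@H](c1coc2cc(OCc3ccccc3)cc(OCc3ccccc3)c2c1=O)C(c1ccc(OCc2ccccc2)cc1)c1ccc(OCc2ccccc2)cc1 | intermediate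
28 | 3,5-bis(benzyloxy)benzyne | C1#CC(OCc2ccccc2)=CC(OCc2ccccc2)=C1 | intermediate
29 | (2R)-1-[2,4-bis(benzyloxy)-6-hydroxyphenyl]-2-[5,7-bis(benzyloxy)-4-oxo-4H-chromen-3-yl]-3,3-bis[4-(benzyloxy)phenyl]propan-1-one | O=C(c1c(O)cc(OCc2ccccc2)cc1OCc1ccccc1)[C@@H](c1coc2cc(OCc3ccccc3)cc(OCc3ccccc3)c2c1=O)C(c1ccc(OCc2ccccc2)cc1)c1ccc(OCc2ccccc2)cc1 | intermediate
30 | (2R)-2-(5,7-dihydroxy-4-oxo-4H-chromen-3-yl)-3,3-bis(4-hydroxyphenyl)-1-(2,4,6-trihydroxyphenyl)propan-1-one | O=C(c1c(O)cc(O)cc1O)[C@@H](c1coc2cc(O)cc(O)c2c1=O)C(c1ccc(O)cc1)c1ccc(O)cc1 | target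

**Step count and risks**

Total step count: 15. Longest linear sequence: 10 steps (steps 3–10, 14, 15).

Steps most likely to fail:

1. Step 14 (aryne insertion). The aryl anion may take a proton from Cα–H or from adventitious acid instead of attacking the acyl carbon. That would give loss of configuration, a ketene-derived by-product or the simple aryl ester. Excess aryne may also arylate the product phenoxide, and fluoride may enolise the product ketone.
 Fallback, from 18 and 19, returning at 30: phenol 19 is benzylated (BnBr, K2CO3, DMF) to 1,3,5-tris(benzyloxy)benzene F1. Acid 18 is activated with trifluoroacetic anhydride in CH2Cl2 at 0 °C as the mixed trifluoroacetic anhydride F2. F2 acylates F1 in a Friedel–Crafts reaction without a metal Lewis acid, giving (2R)-2-[5,7-bis(benzyloxy)-4-oxo-4H-chromen-3-yl]-3,3-bis[4-(benzyloxy)phenyl]-1-[2,4,6-tris(benzyloxy)phenyl]propan-1-one F3. Hydrogenolysis of its seven benzyl ethers under the conditions of step 15 gives 30.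

2. Step 9 (Evans alkylation). The very ionisable chloride may be consumed by base-induced α-elimination or self-coupling, the enolate may react at oxygen, or slow alkylation may let the enolate decompose or epimerise the product, eroding facial control.
 Fallback, from 10 and 4, returning at 18: ester 10 is converted (LiN(SiMe3)2, Me3SiCl, THF, −78 °C) into its tert-butyl trimethylsilyl ketene acetal F4. F4 is alkylated by 4 under ZnCl2 catalysis in CH2Cl2 at −40 °C (SN1-type Mukaiyama alkylation, no strong base) to racemic tert-butyl 2-[5,7-bis(benzyloxy)-4-oxo-4H-chromen-3-yl]-3,3-bis[4-(benzyloxy)phenyl]propanoate F5. TFA gives the racemic acid F6, and preparative chromatography on a chiral stationary phase delivers the R enantiomer 18.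

3. Step 10 (auxiliary cleavage). Hydroperoxide may add to chromone C2 (epoxidation or ring opening) faster than it cleaves the congested imide, and prolonged exposure to hydroxide may epimerise Cα.
 Fallback, from 16, returning at 18: transesterification with bromomagnesium allyloxide (allyl alcohol, MeMgBr, THF, 0 °C) gives prop-2-en-1-yl (2R)-2-[5,7-bis(benzyloxy)-4-oxo-4H-chromen-3-yl]-3,3-bis[4-(benzyloxy)phenyl]propanoate F7. Deallylation with Pd(PPh3)4 and morpholine in THF at rt gives 18 under neutral conditions.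

Further compounds
F1 | step 14 | 1,3,5-tris(benzyloxy)benzene | c1c(OCc2ccccc2)cc(OCc2ccccc2)cc1OCc1ccccc1
F2 | step 14 | (2R)-2-[5,7-bis(benzyloxy)-4-oxo-4H-chromen-3-yl]-3,3-bis[4-(benzyloxy)phenyl]propanoic trifluoroacetic anhydride | FC(F)(F)C(=O)OC(=O)[C@@H](c1coc2cc(OCc3ccccc3)cc(OCc3ccccc3)c2c1=O)C(c1ccc(OCc2ccccc2)cc1)c1ccc(OCc2ccccc2)cc1
F3 | step 14 | (2R)-2-[5,7-bis(benzyloxy)-4-oxo-4H-chromen-3-yl]-3,3-bis[4-(benzyloxy)phenyl]-1-[2,4,6-tris(benzyloxy)phenyl]propan-1-one | O=C(c1c(OCc2ccccc2)cc(OCc2ccccc2)cc1OCc1ccccc1)[C@@H](c1coc2cc(OCc3ccccc3)cc(OCc3ccccc3)c2c1=O)C(c1ccc(OCc2ccccc2)cc1)c1ccc(OCc2ccccc2)cc1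
F4 | step 9 | tert-butyl trimethylsilyl ketene acetal of 10 | CC(C)(C)OC(O[Si](C)(C)C)=Cc1coc2cc(OCc3ccccc3)cc(OCc3ccccc3)c2c1=O
F5 | step 9 | racemic tert-butyl 2-[5,7-bis(benzyloxy)-4-oxo-4H-chromen-3-yl]-3,3-bis[4-(benzyloxy)phenyl]propanoate | CC(C)(C)OC(=O)C(c1coc2cc(OCc3ccccc3)cc(OCc3ccccc3)c2c1=O)C(c1ccc(OCc2ccccc2)cc1)c1ccc(OCc2ccccc2)cc1
F6 | step 9 | racemic 2-[5,7-bis(benzyloxy)-4-oxo-4H-chromen-3-yl]-3,3-bis[4-(benzyloxy)phenyl]propanoic acid | OC(=O)C(c1coc2cc(OCc3ccccc3)cc(OCc3ccccc3)c2c1=O)C(c1ccc(OCc2ccccc2)cc1)c1ccc(OCc2ccccc2)cc1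
F7 | step 10 | prop-2-en-1-yl (2R)-2-[5,7-bis(benzyloxy)-4-oxo-4H-chromen-3-yl]-3,3-bis[4-(benzyloxy)phenyl]propanoate | C=CCOC(=O)[C@@H](c1coc2cc(OCc3ccccc3)cc(OCc3ccccc3)c2c1=O)C(c1ccc(OCc2ccccc2)cc1)c1ccc(OCc2ccccc2)cc1
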